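A direct plan would make ring B as a quinone epoxide and attach the chain afterwards: sulfonylquinone A1 would be epoxidised under tartrate control to A2, reduced and silylated, its sulfone turned by reductive lithiation into oxiranyllithium A3, and A3 added to (2Z)-3-iodobut-2-enal A4; ring A would then be joined at C3′–C4′ by cross-coupling. Its weakest steps would be:
(a) the addition of A3 to A4, a carbanion type untested on sulfonyl oxiranes, in which an open transition state would decide C1′ on precious late material;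
(b) the epoxidation of A1, which would set the absolute configuration through a tartrate aggregate anchored on the other alkene, so its facial control would be unproven;
(c) the sulfinate addition, triple silylation and desilylation, about four steps that would add no atom of the target.

**Plan of the new route**
Cuts: C3′–C4′ (last, silicon cross-coupling after trans-hydrosilylation of a C2′≡C3′ alkyne), the two oxirane C–O bonds, C2–H and C5–H, and C1′–C(aryl). C1′ is the acyl carbon taken up by the aryllithium of a 1,4-dimethoxybenzene, and it is the only stereocentre of ring B set by a reagent.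
Ring order: anodic dearomatisation gives ring B as a quinone bisketal, and the oxirane is closed next. There C1′–OH is allylic to one ring alkene only (C1=C6), and C1 bears the ketal carbon C2 geminal to C1′, so 1,2-allylic strain relays C1′ to C1 and C6. Hydride then sets C2 and C5 from the oxirane face, and ring A is cyclised in a second branch.
No sulfone, oxiranyl anion or reagent-controlled epoxidation occurs, and one silyl group suffices.

Key step: step 7

Remark: atoms are numbered as in the target (ring B: C1 quaternary oxirane carbon, C6 oxirane CH, C2 and C5 carbinols, C4 bearing CH2OH; chain: C1′ carbinol to C5′ on ring A).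

**Ring B branch**

Step 1
Reactants: 1 4-bromo-2,5-dimethoxybenzaldehyde
Product: 2 (4-bromo-2,5-dimethoxyphenyl)methanol
Conditions: NaBH4 (0.6 equiv), MeOH/THF, 0 °C
Reagents that add atoms: none
Why: Borohydride reduction of the aryl aldehyde gives the benzylic alcohol that ends as the C4 hydroxymethyl group and leaves the aryl bromide untouched.

Step 2
Reactants: 2 (4-bromo-2,5-dimethoxyphenyl)methanol
Product: 3 [(4-bromo-2,5-dimethoxyphenyl)methoxy](tert-butyl)dimethylsilane
Conditions: TBSCl (1.1 equiv), imidazole (2 equiv), DMF, rt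
Reagents that add atoms: tert-butyl(chloro)dimethylsilane, CC(C)(C)[Si](C)(C)Cl
Why: Silyl ether formation masks the one hydroxyl that would quench the aryllithium and that must not direct the later epoxidation to the C3=C4 alkene.

Step 3
Reactants: 4 but-2-ynoic acid
Product: 5 N-methoxy-N-methylbut-2-ynamide
Conditions: MeNH(OMe)·HCl (1.1 equiv), EDC·HCl (1.2 equiv), i-Pr2NEt (2.5 equiv), CH2Cl2, 0 °C to rt
Reagents that add atoms: N,O-dimethylhydroxylamine hydrochloride, Cl.CNOC
Why: Carbodiimide-mediated amide formation gives the Weinreb amide, an acyl donor that stops at the ketone stage.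

Step 4
Reactants: 3 [(4-bromo-2,5-dimethoxyphenyl)methoxy](tert-butyl)dimethylsilane; 5 N-methoxy-N-methylbut-2-ynamide
Product: 7 1-[4-({[tert-butyl(dimethyl)silyl]oxy}methyl)-2,5-dimethoxyphenyl]but-2-yn-1-one, via aryllithium 6 (not isolated)
Conditions: n-BuLi (1.05 equiv), THF, −78 °C; then 5 (1.2 equiv), −78 to −30 °C; aq NH4Cl
Reagents that add atoms: none
Why: Bromine–lithium exchange and Weinreb ketone synthesis, in which the chelated tetrahedral adduct persists until the quench, join C1′ to the arene carbon that becomes C1 without over-addition.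

Step 5
Reactants: 7 1-[4-({[tert-butyl(dimethyl)silyl]oxy}methyl)-2,5-dimethoxyphenyl]but-2-yn-1-one
Product: 8 (1S)-1-[4-({[tert-butyl(dimethyl)silyl]oxy}methyl)-2,5-dimethoxyphenyl]but-2-yn-1-ol
Conditions: (R)-Alpine-Borane [B-isopinocampheyl-9-borabicyclo[3.3.1]nonane from (+)-α-pinene] (2.5 equiv), neat, rt; then CH3CHO; HOCH2CH2NH2, Et2O
Reagents that add atoms: none
Why: Midland reduction of an alkynyl ketone, in which the pinanyl β-hydrogen is transferred through a boat-like six-membered transition state with the slim propynyl group beside the pinane methyl and the aryl group turned away, sets C1′ as (S).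

Step 6
Reactants: 8 (1S)-1-[4-({[tert-butyl(dimethyl)silyl]oxy}methyl)-2,5-dimethoxyphenyl]but-2-yn-1-ol
Product: 9 (1S)-1-[4-({[tert-butyl(dimethyl)silyl]oxy}methyl)-3,3,6,6-tetramethoxycyclohexa-1,4-dien-1-yl]but-2-yn-1-ol
Conditions: constant-current electrolysis (graphite anode, Pt cathode, undivided cell), 1% KOH in MeOH, 0 °C
Reagents that add atoms: methanol, CO
Why: Anodic bis-methoxylation of a 1,4-dimethoxybenzene (quinone bisketal synthesis), in which the arene radical cation is trapped by methoxide at the two methoxy-bearing carbons, dearomatises ring B and leaves C1′, the alkyne and the silyl ether untouched.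

Step 7
Reactants: 9 (1S)-1-[4-({[tert-butyl(dimethyl)silyl]oxy}methyl)-3,3,6,6-tetramethoxycyclohexa-1,4-dien-1-yl]but-2-yn-1-ol
Product: 10 (1S)-1-[(1S,6R)-4-({[tert-butyl(dimethyl)silyl]oxy}methyl)-2,2,5,5-tetramethoxy-7-oxabicyclo[4.1.0]hept-3-en-1-yl]but-2-yn-1-ol
Conditions: VO(acac)2 (10 mol %), t-BuOOH (5.5 M in decane, 2 equiv), CH2Cl2, 0 °C to rt
Reagents that add atoms: tert-butyl hydroperoxide, CC(C)(C)OO
Why: The C1′ hydroxyl and tert-butyl hydroperoxide bind as alkoxide and alkylperoxide to pentavalent vanadium, and the activated peroxide oxygen is passed within this complex to C1 and C6 in one concerted step, so the oxirane is closed by a formal [2+1] oxygen-atom transfer and is necessarily cis-fused. The closest known reaction type is the vanadium-catalysed epoxidation of secondary allylic alcohols that carry a substituent on the alkene carbon geminal to the carbinol, which gives erythro epoxy alcohols. In 9 that geminal substituent is the ketal carbon C2, so 1,2-allylic strain turns the C1′–H bond into the ring plane beside C2, holds the hydroxyl about 45° out of that plane on one face and the propynyl group on the other, and oxygen enters on the hydroxyl face; C1 and C6 are thus set together by C1′, with the oxirane oxygen anti to the C1′ hydroxyl along C1′–C1–C6 as in the target. The step needs site selectivity between the two ring alkenes and facial selectivity, and one hydroxyl secures both, since the C3=C4 alkene has only a silyl ether beside it and ring B has no other stereocentre that could oppose C1′. The alkyne, the ketals and the silyl ether are inert to the reagent, and the main risk is the low nucleophilicity of an alkene flanked by two ketal carbons.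

Step 8
Reactants: 10 (1S)-1-[(1S,6R)-4-({[tert-butyl(dimethyl)silyl]oxy}methyl)-2,2,5,5-tetramethoxy-7-oxabicyclo[4.1.0]hept-3-en-1-yl]but-2-yn-1-ol
Product: 11 (1S,6R)-4-(hydroxymethyl)-1-[(1S)-1-hydroxybut-2-yn-1-yl]-7-oxabicyclo[4.1.0]hept-3-ene-2,5-dione
Conditions: 48% aq HF, MeCN, 0 °C to rt
Reagents that add atoms: water, O
Why: Acid hydrolysis of both dimethyl ketals (oxocarbenium ion formation and capture by water) unveils the epoxy enedione, the same reagent cleaves the primary silyl ether, and the oxirane should survive because neither of its carbons can support a cation next to a carbonyl group.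

Step 9
Reactants: 11 (1S,6R)-4-(hydroxymethyl)-1-[(1S)-1-hydroxybut-2-yn-1-yl]-7-oxabicyclo[4.1.0]hept-3-ene-2,5-dione
Product: 12 (1S,2S,5R,6S)-4-(hydroxymethyl)-1-[(1S)-1-hydroxybut-2-yn-1-yl]-7-oxabicyclo[4.1.0]hept-3-ene-2,5-diol
Conditions: i-Bu2AlH (7 equiv), THF, −78 °C; Na2SO4·10H2O, then filtration
Reagents that add atoms: none
Why: Oxirane-directed 1,2-reduction of α,β-epoxy ketones, in which aluminium hydride bound to the oxirane oxygen delivers hydride to C2 and C5 from the oxirane face (the other face of C2 is also shielded by the C1′ side chain), makes both new carbinols trans to the oxirane and cis to each other.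

Step 10
Reactants: 12 (1S,2S,5R,6S)-4-(hydroxymethyl)-1-[(1S)-1-hydroxybut-2-yn-1-yl]-7-oxabicyclo[4.1.0]hept-3-ene-2,5-diol
Product: 13 (1S,2S,5R,6S)-1-{(1S,2Z)-3-[benzyl(dimethyl)silyl]-1-hydroxybut-2-en-1-yl}-4-(hydroxymethyl)-7-oxabicyclo[4.1.0]hept-3-ene-2,5-diol
Conditions: BnMe2SiH (1.3 equiv), [(C5Me5)Ru(NCMe)3]PF6 (3 mol %), acetone, 0 °C to rt
Reagents that add atoms: benzyl(dimethyl)silane, C[SiH](C)Cc1ccccc1
Why: Ruthenium-catalysed trans-hydrosilylation of an internal alkyne, which adds H and Si to opposite faces and places silicon on the alkyne carbon remote from the hindered carbinol, gives the (Z)-alkenylsilane with silicon cis to C1′ and tolerates the oxirane and the free hydroxyls.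

**Ring A branch**

Step 11
Reactants: 14 geranyl acetate
Product: 15 (2E)-5-[(2R)-3,3-dimethyloxiran-2-yl]-3-methylpent-2-en-1-yl acetate
Conditions: Shi ketone from D-fructose (30 mol %), KHSO5 (as 2KHSO5·KHSO4·K2SO4), K2CO3, Bu4NHSO4, MeCN/CH2(OMe)2/aq Na2B4O7 buffer, 0 °C
Reagents that add atoms: potassium peroxymonosulfate, [K+].[O-]S(=O)(=O)OO
Why: Shi asymmetric epoxidation, in which the chiral dioxirane attacks the electron-rich 6,7-alkene through a spiro transition state (the 2,3-alkene is deactivated by the allylic acetate), sets the (R)-oxirane carbon that becomes the ring A carbinol.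

Step 12
Reactants: 15 (2E)-5-[(2R)-3,3-dimethyloxiran-2-yl]-3-methylpent-2-en-1-yl acetate
Product: 16 [(1S,5R)-5-hydroxy-2,6,6-trimethylcyclohex-2-en-1-yl]methyl acetate
Conditions: ZrCl4 (0.3 equiv), CH2Cl2, −20 to 0 °C
Reagents that add atoms: none
Why: Lewis-acid epoxide-initiated cation–alkene cyclisation through a chair transition state closes ring A by 6-endo attack of the (E)-alkene on the tertiary oxirane carbon, retains the secondary C–O bond (R), places CH2OAc equatorial and so cis to the hydroxyl (S), and ends by loss of a ring proton to the endocyclic alkene.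

Step 13
Reactants: 16 [(1S,5R)-5-hydroxy-2,6,6-trimethylcyclohex-2-en-1-yl]methyl acetate
Product: 17 [(1S,5R)-5-hydroxy-2,6,6-trimethylcyclohex-2-en-1-yl]methanol
Conditions: K2CO3 (10 mol %), MeOH, rt
Reagents that add atoms: none
Why: Base-catalysed transesterification removes the acetate without touching either stereocentre or the alkene.

Step 14
Reactants: 17 [(1S,5R)-5-hydroxy-2,6,6-trimethylcyclohex-2-en-1-yl]methanol
Product: 18 (1S,5R)-5-hydroxy-2,6,6-trimethylcyclohex-2-ene-1-carbaldehyde
Conditions: TEMPO (10 mol %), PhI(OAc)2 (1.1 equiv), CH2Cl2, 0 °C to rt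
Reagents that add atoms: none
Why: Oxoammonium (TEMPO) oxidation takes the primary alcohol in preference to the hindered secondary one and is neutral enough to avoid epimerisation or conjugation of the β,γ-unsaturated aldehyde.

Step 15
Reactants: 18 (1S,5R)-5-hydroxy-2,6,6-trimethylcyclohex-2-ene-1-carbaldehyde; 19 triiodomethane (iodoform)
Product: 20 (1R,5S)-5-[(E)-2-iodoethenyl]-4,6,6-trimethylcyclohex-3-en-1-ol
Conditions: CrCl2 (6 equiv), THF/1,4-dioxane, 0 °C to rt
Reagents that add atoms: none
Why: Takai iodo-olefination, in which the geminal dichromium species formed from iodoform adds to the aldehyde and eliminates to the (E)-alkenyl iodide under non-basic conditions, tolerates the free hydroxyl and the epimerisable α-centre.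

**Union**

Step 16
Reactants: 13 (1S,2S,5R,6S)-1-{(1S,2Z)-3-[benzyl(dimethyl)silyl]-1-hydroxybut-2-en-1-yl}-4-(hydroxymethyl)-7-oxabicyclo[4.1.0]hept-3-ene-2,5-diol; 20 (1R,5S)-5-[(E)-2-iodoethenyl]-4,6,6-trimethylcyclohex-3-en-1-ol
Product: 22 (1R,2S,5R,6S)-4-(hydroxymethyl)-1-{(1S,2Z,4E)-1-hydroxy-5-[(1S,5R)-5-hydroxy-2,6,6-trimethylcyclohex-2-en-1-yl]-3-methylpenta-2,4-dien-1-yl}-7-oxabicyclo[4.1.0]hept-3-ene-2,5-diol, via cyclic siloxane 21 (not isolated)
Conditions: Bu4NF (3 equiv), THF, 0 °C; then 20 (1.2 equiv), Pd2(dba)3·CHCl3 (5 mol %), rt, degassed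
Reagents that add atoms: none
Why: Fluoride-promoted silicon cross-coupling (Hiyama–Denmark type), in which fluoride removes the benzyl group, the C1′ hydroxyl closes a five-membered siloxane, and transmetalation to the alkenylpalladium iodide and reductive elimination proceed with retention at both sp2 carbons, gives the (2Z,4E)-diene directly in unprotected form.

**Compound list**
1 | 4-bromo-2,5-dimethoxybenzaldehyde | O=Cc1cc(OC)c(Br)cc1OC | starting material
2 | (4-bromo-2,5-dimethoxyphenyl)methanol | OCc1cc(OC)c(Br)cc1OC | intermediate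
3 | [(4-bromo-2,5-dimethoxyphenyl)methoxy](tert-butyl)dimethylsilane | CC(C)(C)[Si](C)(C)OCc1cc(OC)c(Br)cc1OC | intermediate
4 | but-2-ynoic acid | CC#CC(=O)O | starting material
5 | N-methoxy-N-methylbut-2-ynamide | CC#CC(=O)N(C)OC | intermediate
6 | [4-({[tert-butyl(dimethyl)silyl]oxy}methyl)-2,5-dimethoxyphenyl]lithium (not isolated) | [Li]c1cc(OC)c(CO[Si](C)(C)C(C)(C)C)cc1OC | intermediate
7 | 1-[4-({[tert-butyl(dimethyl)silyl]oxy}methyl)-2,5-dimethoxyphenyl]but-2-yn-1-one | CC#CC(=O)c1cc(OC)c(CO[Si](C)(C)C(C)(C)C)cc1OC | intermediate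
8 | (1S)-1-[4-({[tert-butyl(dimethyl)silyl]oxy}methyl)-2,5-dimethoxyphenyl]but-2-yn-1-ol | CC#C[C@H](O)c1cc(OC)c(CO[Si](C)(C)C(C)(C)C)cc1OC | intermediate
9 | (1S)-1-[4-({[tert-butyl(dimethyl)silyl]oxy}methyl)-3,3,6,6-tetramethoxycyclohexa-1,4-dien-1-yl]but-2-yn-1-ol | CC#C[C@H](O)C1=CC(OC)(OC)C(CO[Si](C)(C)C(C)(C)C)=CC1(OC)OC | intermediate
10 | (1S)-1-[(1S,6R)-4-({[tert-butyl(dimethyl)silyl]oxy}methyl)-2,2,5,5-tetramethoxy-7-oxabicyclo[4.1.0]hept-3-en-1-yl]but-2-yn-1-ol | CC#C[C@H](O)[C@]12O[C@H]1C(OC)(OC)C(CO[Si](C)(C)C(C)(C)C)=CC2(OC)OC | intermediate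
11 | (1S,6R)-4-(hydroxymethyl)-1-[(1S)-1-hydroxybut-2-yn-1-yl]-7-oxabicyclo[4.1.0]hept-3-ene-2,5-dione | CC#C[C@H](O)[C@]12O[C@H]1C(=O)C(CO)=CC2=O | intermediate
12 | (1S,2S,5R,6S)-4-(hydroxymethyl)-1-[(1S)-1-hydroxybut-2-yn-1-yl]-7-oxabicyclo[4.1.0]hept-3-ene-2,5-diol (both ring hydroxyls trans to the oxirane) | CC#C[C@H](O)[C@]12O[C@H]1[C@H](O)C(CO)=C[C@@H]2O | intermediate
13 | (1S,2S,5R,6S)-1-{(1S,2Z)-3-[benzyl(dimethyl)silyl]-1-hydroxybut-2-en-1-yl}-4-(hydroxymethyl)-7-oxabicyclo[4.1.0]hept-3-ene-2,5-diol (silicon cis to C1′) | C/C(=C/[C@H](O)[C@]12O[C@H]1[C@H](O)C(CO)=C[C@@H]2O)[Si](C)(C)Cc1ccccc1 | intermediate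
14 | geranyl acetate | CC(=O)OC/C=C(C)/CCC=C(C)C | starting material
15 | (2E)-5-[(2R)-3,3-dimethyloxiran-2-yl]-3-methylpent-2-en-1-yl acetate | CC(=O)OC/C=C(C)/CC[C@H]1OC1(C)C | intermediate
16 | [(1S,5R)-5-hydroxy-2,6,6-trimethylcyclohex-2-en-1-yl]methyl acetate (OH and CH2OAc cis) | CC1=CC[C@@H](O)C(C)(C)[C@H]1COC(C)=O | intermediate
17 | [(1S,5R)-5-hydroxy-2,6,6-trimethylcyclohex-2-en-1-yl]methanol | CC1=CC[C@@H](O)C(C)(C)[C@H]1CO | intermediate
18 | (1S,5R)-5-hydroxy-2,6,6-trimethylcyclohex-2-ene-1-carbaldehyde | CC1=CC[C@@H](O)C(C)(C)[C@H]1C=O | intermediate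
19 | triiodomethane (iodoform) | IC(I)I | starting material
20 | (1R,5S)-5-[(E)-2-iodoethenyl]-4,6,6-trimethylcyclohex-3-en-1-ol | CC1=CC[C@@H](O)C(C)(C)[C@H]1/C=C/I | intermediate
21 | (5S)-5-[(1R,2S,5R,6S)-2,5-dihydroxy-4-(hydroxymethyl)-7-oxabicyclo[4.1.0]hept-3-en-1-yl]-2,2,3-trimethyl-2,5-dihydro-1,2-oxasilole (not isolated) | C[Si]1(C)O[C@@H](C=C1C)[C@]23O[C@H]2[C@H](O)C(CO)=C[C@@H]3O | intermediate
22 | (1R,2S,5R,6S)-4-(hydroxymethyl)-1-{(1S,2Z,4E)-1-hydroxy-5-[(1S,5R)-5-hydroxy-2,6,6-trimethylcyclohex-2-en-1-yl]-3-methylpenta-2,4-dien-1-yl}-7-oxabicyclo[4.1.0]hept-3-ene-2,5-diol | CC1=CC[C@@H](O)C(C)(C)[C@H]1/C=C/C(C)=C\[C@H](O)[C@]12O[C@H]1[C@H](O)C(CO)=C[C@@H]2O | target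

Total step count: 16. Longest linear sequence: 10 steps (steps 1, 2, 4 to 10 and 16, from 1).

**Steps most likely to fail**

1. Step 7. The alkene lies between two ketal carbons and may be too electron-poor to accept oxygen from the vanadium peroxide, so conversion may stall or the carbinol may be oxidised to the ynone instead. The fallback would deliver oxygen as a nucleophile, leaving the route at 9 and rejoining it at 11. Bisketal 9 would be hydrolysed with dilute aqueous oxalic acid in acetone to the quinone 2-({[tert-butyl(dimethyl)silyl]oxy}methyl)-5-[(1S)-1-hydroxybut-2-yn-1-yl]cyclohexa-2,5-diene-1,4-dione F1. F1 would be epoxidised as its sodium alkoxide with Ph3COOH, NaN(SiMe3)2 and diisopropyl tartrate in toluene at −60 °C (tartrate-mediated nucleophilic epoxidation anchored on the C1′ alkoxide, so only the alkene that bears C1′ reacts). The tartrate enantiomer matched to the (S)-alkoxide would be picked in a two-run test. This would give the silylated epoxy dione (1S,6R)-4-({[tert-butyl(dimethyl)silyl]oxy}methyl)-1-[(1S)-1-hydroxybut-2-yn-1-yl]-7-oxabicyclo[4.1.0]hept-3-ene-2,5-dione F2, and aqueous HF in MeCN would then give 11.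

2. Step 16. Under basic fluoride the oxirane may migrate to a neighbouring trans-alkoxide, or the alkenyl–silicon bond may be protonated before transmetalation. The fallback would change from silicon to tin with the hydroxyls masked, setting out from 13 (and from 18 for the partner) and returning at 22. Compound 13 would be silylated on all four hydroxyls (Et3SiOTf, 2,6-lutidine) to the tetrakis(triethylsilyl) ether of 13 F3. Silicon would be exchanged for iodine with retention (N-iodosuccinimide, (CF3)2CHOH/CH2Cl2, 0 °C) to the tetrakis(triethylsilyl) ether of the (Z)-alkenyl iodide F4. F4 would be coupled under neutral Stille conditions [Pd2(dba)3, AsPh3, N-methylpyrrolidone, rt] with tributyl{(E)-2-[(1S,5R)-5-hydroxy-2,6,6-trimethylcyclohex-2-en-1-yl]ethenyl}stannane F5, made from 18 with Bu3SnCHBr2, CrCl2 and LiI. This would give the tetrakis(triethylsilyl) ether of 22 F6, from which Bu4NF buffered with AcOH would release 22.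

3. Step 5. Hydride transfer to the ortho-substituted aryl ketone may be slow enough for dissociation of the borane to compete, which would erode the enantiomeric purity on which every later stereocentre of ring B depends. The fallback would be a resolution, setting out from 7 and returning at 8. NaBH4 with CeCl3 would give racemic 1-[4-({[tert-butyl(dimethyl)silyl]oxy}methyl)-2,5-dimethoxyphenyl]but-2-yn-1-ol F7. Lipase-catalysed acylation with vinyl acetate (an immobilised lipase picked from a panel for the required sense, t-BuOMe) would acylate the (R)-enantiomer to the acetate (1R)-1-[4-({[tert-butyl(dimethyl)silyl]oxy}methyl)-2,5-dimethoxyphenyl]but-2-yn-1-yl acetate F8 and leave (S)-alcohol 8. F8 would be returned to 7 by methanolysis and MnO2 oxidation.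

**Further compounds**
F1 | step 7 | 2-({[tert-butyl(dimethyl)silyl]oxy}methyl)-5-[(1S)-1-hydroxybut-2-yn-1-yl]cyclohexa-2,5-diene-1,4-dione | CC#C[C@H](O)C1=CC(=O)C(CO[Si](C)(C)C(C)(C)C)=CC1=O
F2 | step 7 | (1S,6R)-4-({[tert-butyl(dimethyl)silyl]oxy}methyl)-1-[(1S)-1-hydroxybut-2-yn-1-yl]-7-oxabicyclo[4.1.0]hept-3-ene-2,5-dione | CC#C[C@H](O)[C@]12O[C@H]1C(=O)C(CO[Si](C)(C)C(C)(C)C)=CC2=O
F3 | step 16 | tetrakis(triethylsilyl) ether of 13 (all four hydroxyls silylated, configuration unchanged) | C/C(=C/[C@H](O[Si](CC)(CC)CC)[C@]12O[C@H]1[C@H](O[Si](CC)(CC)CC)C(CO[Si](CC)(CC)CC)=C[C@@H]2O[Si](CC)(CC)CC)[Si](C)(C)Cc1ccccc1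
F4 | step 16 | tetrakis(triethylsilyl) ether of the (Z)-alkenyl iodide (F3 with iodine in place of the benzyl(dimethyl)silyl group, iodine cis to C1′) | C/C(I)=C/[C@H](O[Si](CC)(CC)CC)[C@]12O[C@H]1[C@H](O[Si](CC)(CC)CC)C(CO[Si](CC)(CC)CC)=C[C@@H]2O[Si](CC)(CC)CC
F5 | step 16 | tributyl{(E)-2-[(1S,5R)-5-hydroxy-2,6,6-trimethylcyclohex-2-en-1-yl]ethenyl}stannane | CC1=CC[C@@H](O)C(C)(C)[C@H]1/C=C/[Sn](CCCC)(CCCC)CCCC
F6 | step 16 | tetrakis(triethylsilyl) ether of 22 (the C1′, C2, C5 and CH2 hydroxyls of the ring B part silylated) | CC1=CC[C@@H](O)C(C)(C)[C@H]1/C=C/C(C)=C\[C@H](O[Si](CC)(CC)CC)[C@]12O[C@H]1[C@H](O[Si](CC)(CC)CC)C(CO[Si](CC)(CC)CC)=C[C@@H]2O[Si](CC)(CC)CC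
F7 | step 5 | racemic 1-[4-({[tert-butyl(dimethyl)silyl]oxy}methyl)-2,5-dimethoxyphenyl]but-2-yn-1-ol | CC#CC(O)c1cc(OC)c(CO[Si](C)(C)C(C)(C)C)cc1OC
F8 | step 5 | (1R)-1-[4-({[tert-butyl(dimethyl)silyl]oxy}methyl)-2,5-dimethoxyphenyl]but-2-yn-1-yl acetate | CC#C[C@@H](OC(C)=O)c1cc(OC)c(CO[Si](C)(C)C(C)(C)C)cc1OC
A1 | direct plan | 2-(hydroxymethyl)-5-(4-methylbenzenesulfonyl)cyclohexa-2,5-diene-1,4-dione | Cc1ccc(cc1)S(=O)(=O)C1=CC(=O)C(CO)=CC1=O
A2 | direct plan | (1R,6S)-4-(hydroxymethyl)-1-(4-methylbenzenesulfonyl)-7-oxabicyclo[4.1.0]hept-3-ene-2,5-dione | Cc1ccc(cc1)S(=O)(=O)[C@]12O[C@H]1C(=O)C(CO)=CC2=O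
A3 | direct plan | oxiranyllithium: 2,5-bis[(tert-butyldimethylsilyl)oxy]-4-{[(tert-butyldimethylsilyl)oxy]methyl}-7-oxabicyclo[4.1.0]hept-3-en-1-yllithium, both silyloxy groups trans to the oxirane | [Li][C@]12O[C@H]1[C@H](O[Si](C)(C)C(C)(C)C)C(CO[Si](C)(C)C(C)(C)C)=C[C@@H]2O[Si](C)(C)C(C)(C)C
A4 | direct plan | (2Z)-3-iodobut-2-enal | I/C(C)=C\C=O
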